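## Retrosynthetic overview
1. The last bond made is C3–O (tiglate). A Pd π-allyl 1,3-transposition of a free 3-ene-1,2-diol (C1-OH/C7-OH) with tiglic acid forms it, restores C1=C2 and leaves C7-OH free, so no protecting group is needed.
2. The ene-diol comes from a face-selective Schenck ene reaction (C1–O) on the 7-hydroxy-1-ene. That alcohol comes from SeO2 hydroxylation of the ring methyl (C7–O).
3. The C6–O tiglate comes from Mitsunobu inversion of the Luche alcohol. The C5–OAc comes from Mn(III) α′-acetoxylation of the enone.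
4. No ring is formed. The single carbocycle, all ten skeletal carbons and the C4 stereocentre come from (S)-carvone, with isopropenyl hydrogenated to isopropyl.

Convention and assumption: p-menthane numbering of the target is used throughout (C1 carries C7, C2 is the vinyl CH, C4 carries isopropyl); tiglate means (E)-2-methylbut-2-enoate; commercial (S)-(+)-carvone is taken as enantiopure.

## Route

Step 1
Reactants: 1 (S)-(+)-carvone
Product: 2 (S)-carvotanacetone
Conditions: H2 (1 atm), RhCl(PPh3)3 (1 mol %), toluene, rt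
Reagents that add atoms: none
Why: Wilkinson homogeneous hydrogenation saturates only the unhindered 1,1-disubstituted isopropenyl C=C, so the conjugated trisubstituted enone and the C4 stereocentre bought with 1 are untouched.

Step 2
Reactants: 2 (S)-carvotanacetone
Product: 3 (4R,5R)-5-acetoxy-p-menth-1-en-6-one
Conditions: Mn(OAc)3·2H2O (3 equiv), benzene/AcOH 10:1, reflux (Dean–Stark)
Reagents that add atoms: manganese(III) acetate, CC(=O)[O-].CC(=O)[O-].CC(=O)[O-].[Mn+3]
Why: Mn(III)-mediated α′-acetoxylation of an enone proceeds through the α′ (C5) Mn enolate, and acetate is delivered anti to the neighbouring isopropyl group to give the trans-diequatorial 5R acetate, which is also the thermodynamic epimer.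

Step 3
Reactants: 3 (4R,5R)-5-acetoxy-p-menth-1-en-6-one
Product: 4 (4R,5R,6R)-5-acetoxy-p-menth-1-en-6-ol
Conditions: NaBH4 (1 equiv), CeCl3·7H2O (1.1 equiv), MeOH, −78 to −30 °C; AcOH quench
Reagents that add atoms: none
Why: Luche 1,2-reduction delivers hydride axially (as in carvone to cis-carveol) to give the pseudoequatorial 6R alcohol (cis to isopropyl, trans to OAc), and the cold Ce-buffered medium prevents conjugate reduction and acetyl migration.

Step 4
Reactants: 4 (4R,5R,6R)-5-acetoxy-p-menth-1-en-6-ol; 5 tiglic acid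
Product: 6 (4R,5R,6S)-5-acetoxy-p-menth-1-en-6-yl tiglate
Conditions: 5 (2 equiv), PPh3 (2 equiv), DIAD (2 equiv), toluene, 0 °C to rt
Reagents that add atoms: tiglic acid (5), C/C=C(\C)C(=O)O
Why: Mitsunobu esterification forms the C6–O bond by SN2 inversion of the pseudoequatorial alkoxyphosphonium salt (as in the cis- to trans-carveol inversion), which sets 6S with the tiglate pseudoaxial, cis to OAc and anti to isopropyl.

Step 5
Reactants: 6 (4R,5R,6S)-5-acetoxy-p-menth-1-en-6-yl tiglate
Product: 7 (4R,5R,6S)-5-acetoxy-7-hydroxy-p-menth-1-en-6-yl tiglate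
Conditions: SeO2 (0.5 equiv), t-BuOOH (3 equiv, decane), salicylic acid (10 mol %), CH2Cl2, rt
Reagents that add atoms: tert-butyl hydroperoxide, CC(C)(C)OO; selenium dioxide (catalytic O carrier), O=[Se]=O
Why: SeO2 allylic hydroxylation (ene reaction then [2,3]-shift) attacks the more substituted alkene terminus, where C6–H is oxygenated and misaligned, so only the C7 methyl reacts, while the conjugated tiglate C=C is inert at rt and no stereocentre changes.

Step 6
Reactants: 7 (4R,5R,6S)-5-acetoxy-7-hydroxy-p-menth-1-en-6-yl tiglate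
Product: 9 (1S,4S,5R,6R)-5-acetoxy-1,7-dihydroxy-p-menth-2-en-6-yl tiglate, via tertiary allylic hydroperoxide 8 (not isolated)
Conditions: O2, TPP (0.5 mol %), white LED, CH2Cl2/MeOH 9:1, −10 °C; then PPh3 (1.1 equiv), −10 °C to rt
Reagents that add atoms: dioxygen (as singlet oxygen), O=O
Why: In this Schenck ene reaction singlet oxygen approaches the face opposite the pseudoaxial C6 tiglate and removes the only aligned allylic hydrogen, pseudoaxial C3–H on that same face, so oxygen lands suprafacially on C1 syn to isopropyl (1S), the alkene moves to C2=C3, and PPh3 reduces O–O without touching C–O.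

Step 7
Reactants: 9 (1S,4S,5R,6R)-5-acetoxy-1,7-dihydroxy-p-menth-2-en-6-yl tiglate; 5 tiglic acid
Product: 11 (3S,4S,5R,6S)-5-acetoxy-7-hydroxy-p-menth-1-ene-3,6-diyl ditiglate (target), via spiro dioxaborolane 10 (not isolated)
Conditions: 5 (1.5 equiv), Pd2(dba)3·CHCl3 (2.5 mol %), P(2-furyl)3 (10 mol %), C6F5B(OH)2 (15 mol %), 4 Å MS, THF, 0 °C to rt
Reagents that add atoms: tiglic acid (5), C/C=C(\C)C(=O)O
Why: Proposed new method: dual Pd(0)/arylboronic-acid catalysis for a dehydrative, 1,3-transpositive acyloxylation of a free 3-ene-1,2-diol, in which the electron-poor, non-transmetalating C6F5B(OH)2 condenses reversibly with the 1,2-diol of 9 to give 10 and so turns the pseudoaxial tertiary allylic C1–O into a carbonate-like leaving group; Pd(0) ionises it from the face anti to oxygen, 5 protonates the tethered boronate, and the tiglate thus freed attacks the less hindered C3 terminus anti to Pd, so double inversion moves oxygen from C1 to C3 on the same face (3S, cis to isopropyl), regenerates C1=C2 and, after boronate exchange with fresh 9, releases C7-OH with water as the only by-product; the closest known reaction types are the Tsuji–Trost 1,4-opening of vinyl epoxides and vinyl cyclic carbonates by carboxylic acids and the boron-assisted Pd-catalysed substitution of allylic alcohols.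

## Compound list
1 | (S)-(+)-carvone | CC1=CC[C@@H](CC1=O)C(C)=C | starting material
2 | (S)-carvotanacetone, (5S)-2-methyl-5-isopropylcyclohex-2-en-1-one | C1C=C(C)C(=O)C[C@H]1C(C)C | intermediate
3 | (4R,5R)-5-acetoxy-p-menth-1-en-6-one (OAc trans to isopropyl) | C1C=C(C)C(=O)[C@H](OC(C)=O)[C@H]1C(C)C | intermediate
4 | (4R,5R,6R)-5-acetoxy-p-menth-1-en-6-ol (all-equatorial; OH trans to OAc) | C1C=C(C)[C@@H](O)[C@H](OC(C)=O)[C@H]1C(C)C | intermediate
5 | tiglic acid, (E)-2-methylbut-2-enoic acid | C/C=C(\C)C(=O)O | starting material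
6 | (4R,5R,6S)-5-acetoxy-p-menth-1-en-6-yl tiglate (OTig cis to OAc, both anti to isopropyl) | C1C=C(C)[C@H](OC(=O)/C(C)=C/C)[C@H](OC(C)=O)[C@H]1C(C)C | intermediate
7 | (4R,5R,6S)-5-acetoxy-7-hydroxy-p-menth-1-en-6-yl tiglate | C1C=C(CO)[C@H](OC(=O)/C(C)=C/C)[C@H](OC(C)=O)[C@H]1C(C)C | intermediate
8 | (1S,4S,5R,6R)-5-acetoxy-1-hydroperoxy-7-hydroxy-p-menth-2-en-6-yl tiglate (OOH syn to isopropyl) | C1=C[C@](OO)(CO)[C@H](OC(=O)/C(C)=C/C)[C@H](OC(C)=O)[C@H]1C(C)C | intermediate
9 | (1S,4S,5R,6R)-5-acetoxy-1,7-dihydroxy-p-menth-2-en-6-yl tiglate (C1-OH syn to isopropyl) | C1=C[C@](O)(CO)[C@H](OC(=O)/C(C)=C/C)[C@H](OC(C)=O)[C@H]1C(C)C | intermediate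
10 | 1,7-O-(pentafluorophenyl)boronate of 9 (spiro 1,3,2-dioxaborolane) | C1=C[C@@]2(OB(c3c(F)c(F)c(F)c(F)c3F)OC2)[C@H](OC(=O)/C(C)=C/C)[C@H](OC(C)=O)[C@H]1C(C)C | intermediate
11 | (3S,4S,5R,6S)-5-acetoxy-7-hydroxy-p-menth-1-ene-3,6-diyl ditiglate, CNP0169590.1 | C/C=C(\C)C(=O)O[C@H]1C=C(CO)[C@H](OC(=O)/C(C)=C/C)[C@H](OC(C)=O)[C@H]1C(C)C | target

## Step count and risks
Total steps: 7. Longest linear sequence: 7 (from 1 to 11).

**Step 7 (new method).**
- Risks:
  - ionisation of the hindered tertiary boronate may be slow;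
  - boronic acid alone may cause SN1′ scrambling or participation of the C6 ester;
  - Pd(0) may re-ionise the allylic tiglates of 11;
  - β-hydride elimination would lead on to aromatisation.
- Fallback (known chemistry): it sets out from 9. Cyclodehydration with PPh3/DIAD (toluene, rt to 60 °C) activates the primary OH, the tertiary oxygen closes the ring and C1–O is retained. This gives the spiro vinyl epoxide (1S,4S,5R,6R)-5-acetoxy-1,7-epoxy-p-menth-2-en-6-yl tiglate F1. With 5 (1.5 equiv) and Pd(PPh3)4 (2 mol %) in THF at 0 °C it undergoes the established Pd(0) syn-1,4-addition of a carboxylic acid to a vinyl epoxide and comes back to the route at 11.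

**Step 6.**
- Risks: the ring alkene carries two inductively withdrawing groups, so the ene reaction of the tiglate C=C and abstraction of a carbinol C7–H may compete.
- Fallback: it sets out from 7.
  - Hydroxyl-directed epoxidation (VO(acac)2, t-BuOOH, CH2Cl2, 0 °C) on the face opposite the C6 tiglate gives the epoxy alcohol (1R,2R,4R,5R,6R)-5-acetoxy-1,2-epoxy-7-hydroxy-p-menthan-6-yl tiglate F2.
  - Phenylselenide (PhSeSePh, NaBH4, EtOH, 0 °C) opens it trans-diaxially at C2 to the hydroxy selenide (1S,2S,4R,5R,6R)-5-acetoxy-1,7-dihydroxy-2-(phenylselanyl)-p-menthan-6-yl tiglate F3.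
  - H2O2 (THF, 0 °C) gives the corresponding selenoxide F4. It syn-eliminates away from the carbinol carbon toward C3 (the epoxide-to-allylic-alcohol sequence) and comes back to the route at 9.

**Step 4.**
- Risks: tiglic acid is a weak acid and the allylic alcohol is flanked on both sides, so SN2′ attack at C2, elimination to a diene (then aromatisation) or acetate participation may erode the inversion.
- Fallback: it sets out from 3 and replaces steps 3 and 4. Reagent-controlled reduction with an NADPH-dependent ketoreductase selected from a panel for the 6S alcohol (i-PrOH recycle, pH 7 buffer, 30 °C) gives the pseudoaxial alcohol (4R,5R,6S)-5-acetoxy-p-menth-1-en-6-ol F5. This is esterified with retention using 5 (EDC·HCl, DMAP, CH2Cl2, 0 °C) and comes back to the route at 6.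

## Further compounds
F1 | step 7 | (1S,4S,5R,6R)-5-acetoxy-1,7-epoxy-p-menth-2-en-6-yl tiglate (spiro vinyl epoxide) | C1=C[C@]2(CO2)[C@H](OC(=O)/C(C)=C/C)[C@H](OC(C)=O)[C@H]1C(C)C
F2 | step 6 | (1R,2R,4R,5R,6R)-5-acetoxy-1,2-epoxy-7-hydroxy-p-menthan-6-yl tiglate | C1[C@H]2O[C@@]2(CO)[C@H](OC(=O)/C(C)=C/C)[C@H](OC(C)=O)[C@H]1C(C)C
F3 | step 6 | (1S,2S,4R,5R,6R)-5-acetoxy-1,7-dihydroxy-2-(phenylselanyl)-p-menthan-6-yl tiglate | C1[C@H]([Se]c2ccccc2)[C@](O)(CO)[C@H](OC(=O)/C(C)=C/C)[C@H](OC(C)=O)[C@H]1C(C)C
F4 | step 6 | selenoxide of F3 (configuration at Se undefined) | C1[C@H]([Se](=O)c2ccccc2)[C@](O)(CO)[C@H](OC(=O)/C(C)=C/C)[C@H](OC(C)=O)[C@H]1C(C)C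
F5 | step 4 | (4R,5R,6S)-5-acetoxy-p-menth-1-en-6-ol | C1C=C(C)[C@H](O)[C@H](OC(C)=O)[C@H]1C(C)C
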